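## The problem

Target **24** is a 5α-daucane: a cyclopentane and a cycloheptane fused trans through the quaternary carbon C1 (β-methyl) and the methine C5 (α-H). The numbering used throughout is C1 (fusion carbon with CH3), C2 (CH–OAc), C3 (CH2), C4 (isopropyl carbinol), C5 (fusion CH), C6 (CH–O-anisoyl), C7 (CH2), C8 (methyl-bearing epoxide carbon), C9 (epoxide CH) and C10 (CH–OH); β is the face of the C1 methyl. There are eight stereocentres (C1, C2, C4, C5, C6, C8, C9, C10) and five oxygen functions in four different states.

C1 is the one centre that no neighbour can set. Once it is in place its pseudo-axial methyl can steer much of the rest: a C10 carbonyl is attacked anti to it, the equatorial C2–H is the one within reach of a directing group on C10, and a C5 enolate or the C8=C9 alkene is attacked from the α face. C4 is the exception, because the two faces of a C4=C5 double bond differ only by CH3 versus CH2 on C1; C4 therefore needs a relay, here through a hydroxyl at C6.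

The fragile parts are the trisubstituted epoxide next to the free C10 hydroxyl, the C2 acetate lying syn-1,3 to that hydroxyl (acyl migration), and the tertiary C4 alcohol (elimination, or retro-aldol while C6 is a ketone). An 8,9-alkene β,γ to a C6 ketone can also slip into conjugation. C2 is an unactivated methylene flanked by a quaternary carbon, and the three secondary oxygens must end as acetate, anisoate and free hydroxyl.

The feature that makes the key step possible is that the fifteen skeletal carbons are an unrearranged head-to-tail farnesyl chain. Only C1–C10 (seven-membered ring) and C4–C5 (five-membered ring) are not chain bonds, and the isopropyl group, both methyls and the C8=C9 double bond sit where farnesyl diphosphate **3** already has them.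

## Retrosynthesis

**24 ⇒ 23 ⇒ 22 ⇒ 21 (C8–O and C9–O).** The epoxide is the most fragile group and is made last. A free allylic C10 hydroxyl would deliver a peracid to the β face, so the hydroxyl of **21** is masked as the silyl ether **22**; with no hydrogen-bond delivery, the pseudo-axial C1 methyl should send the oxidant to the α face to give **23**. Epoxidising at the enone stage (**20**) and reducing afterwards was set aside because the sense of an epoxy-ketone reduction next to C1 is not predictable. **21** has two stereocentres fewer than **24**.

**21 ⇒ 20 ⇒ 19 (C10–H and the acetyl C–O).** The C10 carbinol is cut back to the enone **20**: hydride should add anti to the C1 methyl and give the 10β-alcohol. The acetate is put on at **19**, where C2–OH is the only secondary hydroxyl; doing it after the reduction would leave two similar neopentyl alcohols to tell apart.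

**19 ⇒ 16 (C2–O).** C2 can be reached chemically only from C10. In **16** the ketone sits on the quaternary C1, and its pyridylmethyl imine **17** can hold a copper–oxygen species over the equatorial (β) C2–H, giving **18** and, after hydrolysis, **19**. This replaces an undefined hydroxylase by a directed C–H hydroxylation with a known site rule. The forward step must choose the methylene over the C1 methyl and tolerate the conjugated alkene.

**16 ⇒ 15 (C10=O).** Allylic oxidation of the C8=C9 alkene. It is placed after esterification, so that C7 is deactivated by the C6 acyloxy group, and after the C4=C5 alkene has been consumed, because a tetrasubstituted alkene would be oxidised first.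

**15 ⇒ 13 + 14 (ester C–O).** Acylation of the diol **13** with 4-methoxybenzoyl chloride **14** at the only secondary hydroxyl. **13** has the constitution and configuration of the plant diol jaeschkeanadiol, a useful reference point.

**13 ⇒ 12 ⇒ 11 (C6–H and C5–H).** The 6α-alcohol is cut to the β-hydroxy ketone **12**, so that the C4 hydroxyl can deliver hydride to the β face of C6. **12** is cut to the epoxy ketone **11**, whose reductive Cα–O cleavage leaves the C4 oxygen untouched and puts hydrogen on C5. Hydroboration of a C5=C6 alkene would be shorter, but it cannot distinguish that alkene from the less hindered C8=C9.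

**11 ⇒ 10 ⇒ 9 ⇒ 8 (epoxide oxygen on C4/C5, C6–H).** The 4β,5β-epoxide is delivered by a 6β-hydroxyl in **9**. The hydroxyl is lost again as the ketone **11**, and its carbon is re-reduced from the other side later. This relay costs three steps but turns an uncontrolled epoxidation into a directed one. **9** comes from the dienone **8** by a reagent-controlled reduction.

**8 ⇒ 7 ⇒ 5 (C6 oxygen).** The dienone **8** is cut to the tertiary allylic alcohols **7** (oxidative 1,3-transposition) and these to daucene **5** (ene reaction with singlet oxygen). Singlet oxygen selects the tetrasubstituted alkene over C8=C9, and the transposition erases the C4 centre that the ene reaction cannot control, so both epimers of **7** converge.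

**5 ⇒ 3 (C1–C10 and C4–C5).** Both rings and C1 in one enzymatic cation–olefin bicyclisation of **3**, passing through the tertiary allylic diphosphate **4**. No other cut removes two rings, a quaternary stereocentre and all skeletal C–C bonds at once; the price is that every oxygen must be introduced afterwards. The forward step must deliver the (R) series and a single double-bond isomer.

**3 ⇒ 2 ⇒ 1 (C–O–P).** Diphosphorylation of the allylic bromide **2** made from commercial farnesol **1**.

## Roads not taken

**Alternative 1:** Bis-allylsilane [4+3] annulation. The cut is C6–C7 and C9–C10. Forward, the trans-cyclopentane dialdehyde **A1** and the 2-(silylmethyl)allylsilane **A2** undergo two successive Lewis-acid-promoted allylsilane additions that close the seven-membered ring and give the 8-methylene-6,10-diol **A3**.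
- Merits: fully chemical and convergent. The C2 oxygen and the trans ring fusion arrive with **A1**, so no C–H oxidation is needed, and both ring carbinols form in the ring-closing step. In these respects it is better than the chosen plan.
- Weak points: C6 (α) and C10 (β) are set in two different events, one intermolecular and one a seven-membered closure, with only substrate control. The exocyclic methylene must then be moved regioselectively into C8=C9 rather than C7=C8. The two secondary hydroxyls of **A3** must be differentiated, the isopropyl group must still be added at C4, and **A1** (quaternary C1, epimerisable C5 aldehyde) needs its own enantioselective synthesis.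
- Comparison: the chosen plan sets against this that the farnesyl chain supplies the isopropyl group, the C8 methyl, the endocyclic C8=C9 alkene and C1 in one step. It pays with a long oxidation sequence.

**Alternative 2:** Decalin-to-hydroazulene semipinacol shift. The cut is C1–C5, read backwards as a 1,2-shift. Forward, in the all-cis hydroxy mesylate **A5**, derived from (S)-Wieland–Miescher ketone **A4**, C1 migrates from the carbinol carbon C6 to the mesylate carbon C5 and gives the trans-fused hydroazulen-6-one **A6**.
- Merits: C1 comes from a robust organocatalytic annulation. The shift is stereospecific (antiperiplanar), so the trans fusion at C5 is certain, and oxygen is already at C4, C6 and C10. On certainty of C1 and C5 and on the placement of the C6 and C10 oxygens it is better than the chosen plan, which needs an enzyme screen and two oxidations for the same result.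
- Weak points: **A6** has neither the C8 methyl, the C8=C9 alkene, the isopropyl group nor the C2 oxygen. Adding them means many steps on the ketone and ketal, and C2 would still need the same C10-directed C–H hydroxylation.
- Comparison: the chosen plan has all carbons in place after step 3 and should be shorter overall.

**Alternative 3:** Late Nozaki–Hiyama–Kishi closure. The cut is C9–C10. Forward, the (Z)-vinyl iodide/aldehyde **A7** is closed by a chromium/nickel-mediated coupling to the cycloheptenol **A8**, with both esters already in place.
- Merits: the most convergent end-game. The coupling tolerates esters and silyl ethers, and **A8** is the 4-O-silyl analogue of compound **21**, so only silylation of C10–OH, epoxidation and desilylation would remain. It needs no allylic oxidation and no C–H hydroxylation on the bicycle, which is better than the chosen plan.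
- Weak points: the C10 configuration (β needed) is left to substrate control in a seven-membered closure onto a neopentyl aldehyde. The whole difficulty is shifted into **A7**, a cyclopentane with five stereocentres, two of them quaternary, and three differentiated oxygens, for which no short synthesis is evident.
- Comparison: the chosen plan sets C10 by a hydride reduction whose sense follows from the adjacent methyl, and builds the other centres on a rigid bicycle.

Key step: step 3

Assumptions:
- α/β descriptors refer to the daucane skeleton with the C1 methyl β; all daucanes below have C1 configured as in **5**.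
- The enzyme-bound tertiary allylic diphosphate **4** is drawn as the (3R) isomer; this centre is fixed by the synthase and does not reach **5**.
- Diphosphates are drawn as free acids, although **3** is handled as its ammonium salt.

## Route

Step 1
Reactants: 1 (2E,6E)-farnesol
Product: 2 (2E,6E)-farnesyl bromide
Conditions: PBr3 (0.4 equiv), Et2O, −10 °C; used crude
Reagents that add atoms: phosphorus tribromide, BrP(Br)Br
Why: Bromination of a primary allylic alcohol through its bromophosphite; at low temperature the displacement should be direct, without allylic transposition or loss of the (2E) geometry.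

Step 2
Reactants: 2 (2E,6E)-farnesyl bromide
Product: 3 (2E,6E)-farnesyl diphosphate (tris-ammonium salt)
Conditions: (Bu4N)3HP2O7 (2 equiv), MeCN, rt; then Dowex 50W (NH4+ form), aq. NH4HCO3, lyophilisation
Reagents that add atoms: tris(tetrabutylammonium) hydrogen diphosphate, CCCC[N+](CCCC)(CCCC)CCCC.CCCC[N+](CCCC)(CCCC)CCCC.CCCC[N+](CCCC)(CCCC)CCCC.OP(=O)([O-])OP(=O)([O-])[O-]
Why: SN2 displacement of the primary allylic bromide by the diphosphate anion in a dipolar aprotic solvent, the standard chemical diphosphorylation of prenyl halides; ion exchange gives the water-soluble salt the enzyme accepts.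

Step 3
Reactants: 3 (2E,6E)-farnesyl diphosphate
Product: 5 (R)-daucene, via (3R)-nerolidyl diphosphate 4 (not isolated)
Conditions: recombinant daucene synthase (class 1 sesquiterpene synthase, selected for the (R) series), MgCl2 (10 mM), HEPES buffer pH 7.5, dithiothreitol, 30 °C, pentane overlay
Reagents that add atoms: none
Why: Class 1 terpene-synthase cyclisation, the closest known reaction type being the carotol- and daucene-forming sesquiterpene synthases of Apiaceae. MgCl2-assisted ionisation of 3 and return of diphosphate to C3 give 4, whose re-ionisation from the cisoid conformer supplies the (Z)-allyl cation that a cis double bond in a seven-membered ring requires. The cation terminus (daucane C10) is attacked by the 6,7-double bond at its methyl-bearing carbon (C1), a 7-endo-trig cation–olefin closure that forms C1–C10; the charge building up at C5 is captured at once by the distal double bond in a 5-exo-trig closure that forms C4–C5 and leaves the 2-propyl cation. A 1,2-hydride shift from C4 and loss of the C5 proton give the C4=C5 double bond, so C1 is the only stereocentre that survives. Its configuration is set solely by the enantioface of the 6,7-alkene that the active-site contour presents to the allyl cation. The step needs 1,7- instead of 1,6-, 1,10- or 1,11-closure, five-ring formation without a free secondary cation, and one site of final deprotonation; the achiral substrate secures only the connectivity through the positions and geometry of its three double bonds, which is why a synthase and no small reagent is used. The enzyme is to be selected by chiral GC of the product.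

Step 4
Reactants: 5 (R)-daucene
Product: 7 dauca-5,8-dien-4-ol (mixture of both C4 epimers), via 4-hydroperoxydauca-5,8-diene 6 (not isolated)
Conditions: O2, tetraphenylporphyrin (cat.), visible light, CH2Cl2, −40 °C; then PPh3, −40 °C to rt; used crude
Reagents that add atoms: dioxygen, O=O
Why: Schenck ene reaction of singlet oxygen, which reacts with the tetrasubstituted C4=C5 alkene far faster than with the trisubstituted C8=C9. Hydrogen should be taken from C6, the group geminal to the bulky quaternary C1 (large-group effect; isopropyl methine hydrogens are poor donors), placing oxygen on C4. The C4 configuration is not controlled and is erased in step 5.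

Step 5
Reactants: 7 dauca-5,8-dien-4-ol (mixture of both C4 epimers)
Product: 8 dauca-4,8-dien-6-one
Conditions: pyridinium chlorochromate [C5H5NH][CrO3Cl], NaOAc, 4 Å molecular sieves, CH2Cl2, rt
Reagents that add atoms: pyridinium chlorochromate, [O-][Cr](=O)(=O)Cl.c1cc[nH+]cc1
Why: Babler–Dauben oxidative 1,3-transposition: the tertiary allylic chromate ester undergoes a [3,3] shift to C6 and is oxidised there, so both epimers of 7 converge on one dienone. The acetate buffer is meant to keep the β,γ-placed C8=C9 alkene from moving into conjugation.

Step 6
Reactants: 8 dauca-4,8-dien-6-one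
Product: 9 dauca-4,8-dien-6β-ol
Conditions: (S)-2-methyl-CBS-oxazaborolidine (20 mol %), catecholborane, toluene, −78 °C
Reagents that add atoms: none
Why: Corey–Bakshi–Shibata reduction with the fully substituted alkenyl flank as the large group; the (S)-catalyst should deliver hydride to the α face and set C6 as the β-alcohol. This is matched with the substrate, whose pseudo-axial C1 methyl screens the β face. Catecholborane at −78 °C should leave C8=C9 alone, and the hindered β-carbon disfavours conjugate reduction.

Step 7
Reactants: 9 dauca-4,8-dien-6β-ol
Product: 10 4β,5β-epoxydauc-8-en-6β-ol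
Conditions: VO(acac)2 (5 mol %), t-BuOOH (anhydrous, 1.5 equiv), 2,6-lutidine, CH2Cl2, 0 °C
Reagents that add atoms: tert-butyl hydroperoxide, CC(C)(C)OO
Why: Vanadium-catalysed hydroxyl-directed epoxidation: the peroxide bound to the C6 vanadate is delivered to the face of the allylic hydroxyl, so the 6β-OH sets C4 and C5 as the β-epoxide. C8=C9 is only homoallylic and trisubstituted and should react far more slowly.

Step 8
Reactants: 10 4β,5β-epoxydauc-8-en-6β-ol
Product: 11 4β,5β-epoxydauc-8-en-6-one
Conditions: Dess–Martin periodinane, NaHCO3, CH2Cl2, 0 °C
Reagents that add atoms: none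
Why: Dess–Martin oxidation of a secondary alcohol under buffered, non-acidic conditions that should spare the tetrasubstituted epoxide and the β,γ-alkene.

Step 9
Reactants: 11 4β,5β-epoxydauc-8-en-6-one
Product: 12 4β-hydroxy-5α-dauc-8-en-6-one
Conditions: SmI2 (2.5 equiv), THF/MeOH, −90 °C
Reagents that add atoms: none
Why: Samarium diiodide cleavage of the Cα–O bond of an α,β-epoxy ketone gives the aldol with the C4–O bond, and hence the C4 configuration, untouched. The samarium enolate should be protonated at C5 from the α face, anti to the pseudo-axial C1 methyl and the C4 alkoxide; this is also the more stable trans fusion, with the isopropyl group trans to C6.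

Step 10
Reactants: 12 4β-hydroxy-5α-dauc-8-en-6-one
Product: 13 5α-dauc-8-ene-4β,6α-diol (jaeschkeanadiol)
Conditions: Me4NBH(OAc)3, MeCN/AcOH 1:1, −30 °C
Reagents that add atoms: none
Why: Evans–Saksena hydroxyl-directed reduction: the C4 alkoxy(diacetoxy)borohydride delivers hydride intramolecularly to the β face of the C6 carbonyl, so the new hydroxyl is α (anti-1,3-diol).

Step 11
Reactants: 13 5α-dauc-8-ene-4β,6α-diol; 14 4-methoxybenzoyl chloride
Product: 15 4β-hydroxy-5α-dauc-8-en-6α-yl 4-methoxybenzoate
Conditions: DMAP, pyridine, CH2Cl2, 0 °C to rt
Reagents that add atoms: none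
Why: DMAP-catalysed acylation of the only secondary hydroxyl; the tertiary C4 alcohol should not react under these conditions.

Step 12
Reactants: 15 4β-hydroxy-5α-dauc-8-en-6α-yl 4-methoxybenzoate
Product: 16 4β-hydroxy-10-oxo-5α-dauc-8-en-6α-yl 4-methoxybenzoate
Conditions: Rh2(cap)4 (cap = caprolactamate, C6H10NO; 1 mol %), t-BuOOH (70% aq., 5 equiv), K2CO3, CH2Cl2, rt
Reagents that add atoms: tert-butyl hydroperoxide, CC(C)(C)OO
Why: Allylic C–H oxidation by tert-butylperoxyl radicals to the conjugated enone. C7 is deactivated by the neighbouring C6 acyloxy group, as C4 is in Δ5-steroid 3-esters that give 7-ketones, which leaves the methylene on the CH end of the alkene (C10).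

Step 13
Reactants: 16 4β-hydroxy-10-oxo-5α-dauc-8-en-6α-yl 4-methoxybenzoate
Product: 19 2β,4β-dihydroxy-10-oxo-5α-dauc-8-en-6α-yl 4-methoxybenzoate, via picolyl imine 17 (not isolated), via 2β-hydroxy picolyl imine 18 (not isolated)
Conditions: 2-picolylamine, TsOH·H2O (cat.), 4 Å molecular sieves, toluene, 80 °C; then Cu(OTf)2 (1.3 equiv), sodium L-ascorbate (2 equiv), O2 (1 atm), acetone/MeOH 1:1, 50 °C; then aq. Na4EDTA, EtOAc, rt
Reagents that add atoms: dioxygen, O=O; water, O
Why: Imine-directed copper-mediated hydroxylation of a ketone β-C–H bond (Schönecker-type oxidation). The copper–oxygen species held by the imine nitrogen and the pyridine reaches the equatorial C2–H of the methylene next to quaternary C1, as C12 is reached in 17-oxo steroids, and C–O formation with retention gives the 2β-alcohol cis to the C1 methyl. The methyl C–H bonds are stronger and C5–H is axial on the other face; hydrolysis on work-up returns the enone.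

Step 14
Reactants: 19 2β,4β-dihydroxy-10-oxo-5α-dauc-8-en-6α-yl 4-methoxybenzoate
Product: 20 2β-acetoxy-4β-hydroxy-10-oxo-5α-dauc-8-en-6α-yl 4-methoxybenzoate
Conditions: Ac2O, pyridine, DMAP (cat.), CH2Cl2, 0 °C
Reagents that add atoms: acetic anhydride, CC(=O)OC(C)=O
Why: Acetylation of the only secondary hydroxyl (comparable to a steroid 17β-alcohol); the tertiary C4 alcohol should stay free.

Step 15
Reactants: 20 2β-acetoxy-4β-hydroxy-10-oxo-5α-dauc-8-en-6α-yl 4-methoxybenzoate
Product: 21 2β-acetoxy-4β,10β-dihydroxy-5α-dauc-8-en-6α-yl 4-methoxybenzoate
Conditions: NaBH4, CeCl3·7H2O, MeOH, −78 °C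
Reagents that add atoms: none
Why: Luche 1,2-reduction of the enone. Hydride should add to C10 anti to the pseudo-axial methyl on the adjacent C1, as in the reduction of 17-oxo steroids, giving the 10β-alcohol; both esters should survive at this temperature.

Step 16
Reactants: 21 2β-acetoxy-4β,10β-dihydroxy-5α-dauc-8-en-6α-yl 4-methoxybenzoate
Product: 22 2β-acetoxy-4β-hydroxy-10β-(triethylsilyloxy)-5α-dauc-8-en-6α-yl 4-methoxybenzoate
Conditions: Et3SiCl, imidazole, DMF, 0 °C to rt
Reagents that add atoms: chlorotriethylsilane, CC[Si](Cl)(CC)CC
Why: Silylation of the secondary allylic hydroxyl; the tertiary C4 alcohol should not react with the silyl chloride. The ether removes the hydrogen-bond donor that would otherwise direct the peracid to the β face.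

Step 17
Reactants: 22 2β-acetoxy-4β-hydroxy-10β-(triethylsilyloxy)-5α-dauc-8-en-6α-yl 4-methoxybenzoate
Product: 23 2β-acetoxy-8α,9α-epoxy-4β-hydroxy-10β-(triethylsilyloxy)-5α-daucan-6α-yl 4-methoxybenzoate
Conditions: mCPBA, NaHCO3, CH2Cl2, 0 °C
Reagents that add atoms: 3-chloroperbenzoic acid, OOC(=O)c1cccc(Cl)c1
Why: Prilezhaev epoxidation under steric control. The β face of C8=C9 is screened by the pseudo-axial C1 methyl and the silyloxy group, so the peracid should add from the α face, as with Δ4-3β-acyloxy steroids, setting C8 and C9 together.

Step 18
Reactants: 23 2β-acetoxy-8α,9α-epoxy-4β-hydroxy-10β-(triethylsilyloxy)-5α-daucan-6α-yl 4-methoxybenzoate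
Product: 24 2β-acetoxy-8α,9α-epoxy-4β,10β-dihydroxy-5α-daucan-6α-yl 4-methoxybenzoate (CNP0371526.1)
Conditions: HF·pyridine, excess pyridine, THF, 0 °C
Reagents that add atoms: none
Why: Fluoride cleavage of the triethylsilyl ether under buffered, weakly acidic conditions, chosen to avoid base-induced acetate migration from C2 to C10 and epoxide migration.

## Compound list

1 | (2E,6E)-farnesol | CC(C)=CCC/C(C)=C/CC/C(C)=C/CO | starting material
2 | (2E,6E)-farnesyl bromide | CC(C)=CCC/C(C)=C/CC/C(C)=C/CBr | intermediate
3 | (2E,6E)-farnesyl diphosphate (free acid drawn) | CC(C)=CCC/C(C)=C/CC/C(C)=C/COP(=O)(O)OP(=O)(O)O | intermediate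
4 | (3R,6E)-nerolidyl diphosphate (enzyme-bound) | CC(C)=CCC/C(C)=C/CC[C@@](C)(OP(=O)(O)OP(=O)(O)O)C=C | intermediate
5 | (R)-daucene (dauca-4,8-diene) | CC1=CC[C@@]2(C)CCC(C(C)C)=C2CC1 | intermediate
6 | 4-hydroperoxydauca-5,8-diene (both C4 epimers) | CC1=CC[C@@]2(C)CCC(OO)(C(C)C)C2=CC1 | intermediate
7 | dauca-5,8-dien-4-ol (both C4 epimers) | CC1=CC[C@@]2(C)CCC(O)(C(C)C)C2=CC1 | intermediate
8 | dauca-4,8-dien-6-one | CC1=CC[C@@]2(C)CCC(C(C)C)=C2C(=O)C1 | intermediate
9 | dauca-4,8-dien-6β-ol | O[C@@H]1CC(C)=CC[C@]2(C)C1=C(C(C)C)CC2 | intermediate
10 | 4β,5β-epoxydauc-8-en-6β-ol | O[C@@H]1CC(C)=CC[C@]2(C)[C@]13O[C@@]3(C(C)C)CC2 | intermediate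
11 | 4β,5β-epoxydauc-8-en-6-one | O=C1CC(C)=CC[C@]2(C)[C@]13O[C@@]3(C(C)C)CC2 | intermediate
12 | 4β-hydroxy-5α-dauc-8-en-6-one | O=C1CC(C)=CC[C@]2(C)[C@@H]1[C@](O)(C(C)C)CC2 | intermediate
13 | 5α-dauc-8-ene-4β,6α-diol (jaeschkeanadiol) | O[C@H]1CC(C)=CC[C@]2(C)[C@@H]1[C@](O)(C(C)C)CC2 | intermediate
14 | 4-methoxybenzoyl chloride | COc1ccc(C(Cl)=O)cc1 | starting material
15 | 4β-hydroxy-5α-dauc-8-en-6α-yl 4-methoxybenzoate | COc1ccc(C(=O)O[C@H]2CC(C)=CC[C@]3(C)[C@@H]2[C@](O)(C(C)C)CC3)cc1 | intermediate
16 | 4β-hydroxy-10-oxo-5α-dauc-8-en-6α-yl 4-methoxybenzoate | COc1ccc(C(=O)O[C@H]2CC(C)=CC(=O)[C@]3(C)[C@@H]2[C@](O)(C(C)C)CC3)cc1 | intermediate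
17 | (E)-N-(pyridin-2-ylmethyl) imine of 16 at C10 | COc1ccc(C(=O)O[C@H]2CC(C)=C/C(=N\Cc4ccccn4)[C@]3(C)[C@@H]2[C@](O)(C(C)C)CC3)cc1 | intermediate
18 | 2β-hydroxy derivative of imine 17 | COc1ccc(C(=O)O[C@H]2CC(C)=C/C(=N\Cc4ccccn4)[C@]3(C)[C@@H]2[C@](O)(C(C)C)C[C@H]3O)cc1 | intermediate
19 | 2β,4β-dihydroxy-10-oxo-5α-dauc-8-en-6α-yl 4-methoxybenzoate | COc1ccc(C(=O)O[C@H]2CC(C)=CC(=O)[C@]3(C)[C@@H]2[C@](O)(C(C)C)C[C@H]3O)cc1 | intermediate
20 | 2β-acetoxy-4β-hydroxy-10-oxo-5α-dauc-8-en-6α-yl 4-methoxybenzoate | COc1ccc(C(=O)O[C@H]2CC(C)=CC(=O)[C@]3(C)[C@@H]2[C@](O)(C(C)C)C[C@H]3OC(C)=O)cc1 | intermediate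
21 | 2β-acetoxy-4β,10β-dihydroxy-5α-dauc-8-en-6α-yl 4-methoxybenzoate | COc1ccc(C(=O)O[C@H]2CC(C)=C[C@H](O)[C@]3(C)[C@@H]2[C@](O)(C(C)C)C[C@H]3OC(C)=O)cc1 | intermediate
22 | 2β-acetoxy-4β-hydroxy-10β-(triethylsilyloxy)-5α-dauc-8-en-6α-yl 4-methoxybenzoate | COc1ccc(C(=O)O[C@H]2CC(C)=C[C@H](O[Si](CC)(CC)CC)[C@]3(C)[C@@H]2[C@](O)(C(C)C)C[C@H]3OC(C)=O)cc1 | intermediate
23 | 2β-acetoxy-8α,9α-epoxy-4β-hydroxy-10β-(triethylsilyloxy)-5α-daucan-6α-yl 4-methoxybenzoate | COc1ccc(C(=O)O[C@H]2C[C@@]3(C)O[C@H]3[C@H](O[Si](CC)(CC)CC)[C@]3(C)[C@@H]2[C@](O)(C(C)C)C[C@H]3OC(C)=O)cc1 | intermediate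
24 | 2β-acetoxy-8α,9α-epoxy-4β,10β-dihydroxy-5α-daucan-6α-yl 4-methoxybenzoate (CNP0371526.1) | COc1ccc(C(=O)O[C@H]2C[C@@]3(C)O[C@H]3[C@H](O)[C@]3(C)[C@@H]2[C@](O)(C(C)C)C[C@H]3OC(C)=O)cc1 | target

## Step count and risks

Total: 18 steps. Longest linear sequence: 18 steps (1 → 24); 14 is bought and enters at step 11.

**Step 3 (key step).** The cyclase may turn over slowly, may leak into 1,6-closure or other deprotonation products, or may deliver the enantiomeric series, since nothing in the substrate enforces the fold.

**Step 13.** The hindered, conjugated ketone may condense poorly with the amine, or the amine may add in conjugate fashion or the imine tautomerise. Hydroxylation may also occur at the C1 methyl or with the wrong C2 configuration if the seven-membered ring holds the imine differently from a steroid ring D. Fallback, from 16 back to 19: biocatalytic hydroxylation of 16 with a panel of cytochrome P450 BM3 variants (whole cells, NADPH regeneration), selected for the C2 β-hydrogen. This changes the control element from a substrate-bound directing group to an enzyme pocket and makes no new compound.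

**Step 4.** Hydrogen abstraction may occur from C3 instead of C6, giving C5-oxygenated isomers, or C8=C9 may react partly. Fallback, from 5 back to 7: epoxidation of 5 with one equivalent of mCPBA at −40 °C gives the 4,5-epoxide F1 as a mixture of faces. Isomerisation with diethylaluminium 2,2,6,6-tetramethylpiperidide, Et2Al(TMP), in toluene at 0 °C abstracts a C6 hydrogen and gives 7, which converges in step 5 as before.

**Step 9.** The enolate may be protonated from the β face (cis fusion), the aldol may undergo retro-aldol cleavage, or the 8,9-double bond may move into conjugation while C6 is a ketone. Fallback, from 10 to 15, bypassing 11–13: reductive opening of the epoxy alcohol 10 with Cp2TiCl (from Cp2TiCl2 and Mn dust; trivalent titanium) and 1,4-cyclohexadiene in THF cleaves the C5–O bond by electron transfer. Hydrogen-atom transfer to the C5 radical should occur anti to the bulky titanium alkoxide on C4 and give 5α-dauc-8-ene-4β,6β-diol F2. A Mitsunobu reaction of F2 with 4-methoxybenzoic acid, PPh3 and diisopropyl azodicarboxylate then inverts C6 and gives 15 without any C6 ketone.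

**Step 12.** The oxidation may also attack C7 or the C8 methyl, or oxidise the product further. Fallback, from 15 back to 16: mCPBA epoxidation of 15 gives the 8α,9α-epoxide F3 (either face would serve). Phenylselenide, from (PhSe)2 and NaBH4 in EtOH, opens it at the less substituted C9 to the hydroxy selenide F4. Oxidation with H2O2/pyridine and selenoxide syn-elimination, which can only run towards C10, gives the tertiary allylic alcohol F5. Oxidative 1,3-transposition with pyridinium chlorochromate [C5H5NH][CrO3Cl], as in step 5, then gives 16.

## Further compounds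

F1 | step 4 | 4,5-epoxydauc-8-ene (both epoxide faces) | CC1=CC[C@@]2(C)CCC3(C(C)C)OC23CC1
F2 | step 9 | 5α-dauc-8-ene-4β,6β-diol | O[C@@H]1CC(C)=CC[C@]2(C)[C@@H]1[C@](O)(C(C)C)CC2
F3 | step 12 | 8α,9α-epoxy-4β-hydroxy-5α-daucan-6α-yl 4-methoxybenzoate | COc1ccc(C(=O)O[C@H]2C[C@@]3(C)O[C@H]3C[C@]3(C)[C@@H]2[C@](O)(C(C)C)CC3)cc1
F4 | step 12 | 4β,8α-dihydroxy-9β-(phenylselanyl)-5α-daucan-6α-yl 4-methoxybenzoate | COc1ccc(C(=O)O[C@H]2C[C@@](C)(O)[C@H]([Se]c4ccccc4)C[C@]3(C)[C@@H]2[C@](O)(C(C)C)CC3)cc1
F5 | step 12 | 4β,8α-dihydroxy-5α-dauc-9-en-6α-yl 4-methoxybenzoate | COc1ccc(C(=O)O[C@H]2C[C@@](C)(O)C=C[C@]3(C)[C@@H]2[C@](O)(C(C)C)CC3)cc1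
F0 | step 13 | none | none
A1 | alternative 1 | trans-cyclopentane-1,2-dicarbaldehyde (C1 methyl and formyl, C5 formyl, C4 dioxolane, C2 β-silyloxy) | O=C[C@]1(C)[C@@H](C=O)C2(OCCO2)C[C@H]1O[Si](C)(C)C(C)(C)C
A2 | alternative 1 | 3-(trimethylsilyl)-2-(trimethylsilylmethyl)propene | C=C(C[Si](C)(C)C)C[Si](C)(C)C
A3 | alternative 1 | trans-fused 8-methylene-hydroazulene-6,10-diol (C4 dioxolane, C2 silyl ether) | O[C@H]2CC(=C)C[C@H](O)[C@]3(C)[C@@H]2C4(OCCO4)C[C@H]3O[Si](C)(C)C(C)(C)C
A4 | alternative 2 | (S)-Wieland–Miescher ketone | C[C@]12CCC(=O)C=C1CCCC2=O
A5 | alternative 2 | all-cis decalin hydroxy mesylate (C6 carbinol, C5 mesylate, C4 silyl ether, C10 dioxolane) | C[C@]12CC[C@H](O[Si](C)(C)C(C)(C)C)[C@H](OS(C)(=O)=O)[C@@]1(O)CCCC23OCCO3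
A6 | alternative 2 | trans-fused hydroazulen-6-one (C4 silyl ether, C10 dioxolane) | O=C1CCCC2(OCCO2)[C@]3(C)[C@@H]1[C@@H](O[Si](C)(C)C(C)(C)C)CC3
A7 | alternative 3 | (Z)-vinyl iodide aldehyde (C10 formyl on C1, C9 iodide, both esters, C4 triethylsilyl ether) | COc1ccc(C(=O)O[C@@H](C/C(C)=C\I)[C@H]2[C@](O[Si](CC)(CC)CC)(C(C)C)C[C@@H](OC(C)=O)[C@]2(C)C=O)cc1
A8 | alternative 3 | 8,9-alkene precursor of the target (C4 triethylsilyl ether) | COc1ccc(C(=O)O[C@H]2CC(C)=C[C@H](O)[C@]3(C)[C@@H]2[C@](O[Si](CC)(CC)CC)(C(C)C)C[C@H]3OC(C)=O)cc1
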